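The route rests on disconnecting the benzo ring of the indole at C5–C6. The vicinal bromines on C5 and C6, flanked by hydrogens on C4 and C7, are exactly what a Bergman cycloaromatisation leaves when two bromoalkyne termini bond and the resulting C4/C7 diradical is reduced. One thermal operation therefore closes the six-membered ring onto the pyrrole C2–C3 edge (indole C7a–C3a) and places both benzo bromines without any arene bromination. Its precursor is a 1-tosylpyrrole carrying bromoethynyl groups on C2 and C3, assembled from a 3-bromopyrrole by C2 iodination, twofold alkynylation and bromodesilylation. Detosylation and bromination at C3 and C2 complete the target.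

Key step: step 5

Remark on the chemistry: the target is planar and has no stereocentre or other stereogenic element, so the SMILES defines it fully and no step has to control configuration.

Step 1
Reactants: 1 3-bromo-1-(triisopropylsilyl)pyrrole
Product: 3 3-bromo-1-tosylpyrrole, via 3-bromo-1H-pyrrole 2 (not isolated)
Conditions: TBAF, THF, 0 °C; aqueous wash, crude 2 used at once; NaH, TsCl, THF, 0 °C → rt
Reagents that add atoms: p-toluenesulfonyl chloride, Cc1ccc(cc1)S(=O)(=O)Cl
Why: Fluoride cleaves the N–Si bond (desilylation) and the sensitive 3-bromopyrrole is captured at once as its sodium salt by tosyl chloride (N-sulfonylation), which keeps bromine fixed at C3 and installs the electron-withdrawing, C2-directing group.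

Step 2
Reactants: 3 3-bromo-1-tosylpyrrole
Product: 5 3-bromo-2-iodo-1-tosylpyrrole, via 3-bromo-2-lithio-1-tosylpyrrole 4 (not isolated)
Conditions: LDA, THF, −78 °C; then I2, −78 °C → rt
Reagents that add atoms: iodine, II
Why: Directed lithiation–iodination: C2–H, flanked by the N-sulfonyl group and the C3 bromine, is the most acidic ring proton and should be removed by the non-nucleophilic amide at −78 °C without bromine–lithium exchange, after which iodine traps the aryllithium.

Step 3
Reactants: 5 3-bromo-2-iodo-1-tosylpyrrole; 6 trimethylsilylacetylene
Product: 8 1-tosyl-2,3-bis[(trimethylsilyl)ethynyl]pyrrole, via 3-bromo-1-tosyl-2-[(trimethylsilyl)ethynyl]pyrrole 7 (not isolated)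
Conditions: Pd(PhCN)2Cl2 (5 mol %), [HP(t-Bu)3]BF4 (10 mol %), CuI (5 mol %), 6 (3 equiv), i-Pr2NH, dioxane, rt → 50 °C
Reagents that add atoms: none
Why: Twofold Sonogashira coupling: the C2–I bond should add to palladium first, and the bulky, electron-rich tri-tert-butylphosphine catalyst should then engage the C3–Br bond of the electron-poor N-sulfonylpyrrole under mild heating, with the silyl caps blocking the far alkyne ends.

Step 4
Reactants: 8 1-tosyl-2,3-bis[(trimethylsilyl)ethynyl]pyrrole
Product: 9 2,3-bis(bromoethynyl)-1-tosylpyrrole
Conditions: NBS (2.3 equiv), AgNO3 (0.3 equiv), acetone, rt, dark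
Reagents that add atoms: N-bromosuccinimide, O=C1CCC(=O)N1Br
Why: Silver-catalysed bromodesilylation: Ag(I) converts each silylalkyne into a silver acetylide that N-bromosuccinimide brominates at the sp carbon, while the doubly alkynylated N-sulfonylpyrrole ring should be too electron-poor to be brominated.

Step 5
Reactants: 9 2,3-bis(bromoethynyl)-1-tosylpyrrole; 10 1,4-cyclohexadiene
Product: 12 5,6-dibromo-1-tosylindole, via 5,6-dibromo-1-tosylindole-4,7-diyl 11 (not isolated)
Conditions: 10/PhCl (1:3), 5 mM, degassed, sealed tube, dark, 180 °C
Reagents that add atoms: none
Why: Proposed new method: on heating, the two in-plane alkyne π systems held cis on the pyrrole C2=C3 bond should bond to each other at their bromine-bearing termini (Bergman cycloaromatisation), giving the σ,σ-diradical 11, whose sp2 radicals at C4 and C7 each take a hydrogen atom from a doubly allylic C–H bond of 10, which ends as benzene. The closest known reaction type is the thermal cycloaromatisation of benzo-fused 1,2-bis(bromoethynyl)arenes to 2,3-dibromoacenes in the presence of 1,4-cyclohexadiene, together with Bergman closures of other five-membered heteroarene-fused enediynes; the transfer to a pyrrole-fused bis(bromoalkyne) is the untested part. The single new ring is the six-membered benzo ring, closed by C1–C6 bonding of the hex-3-ene-1,5-diyne unit (endo-dig at both alkynes) across the pre-existing cis ene, so there is no regiochemical alternative and no stereocentre is created. The step needs chemoselectivity: cyclisation and hydrogen capture must be faster than C–Br homolysis, radical addition–elimination at the bromoalkynes and ipso attack of the C7 radical on the tolyl ring. The substrate supports this through the high C2=C3 bond order of an N-sulfonylpyrrole, the buttressing N-tosyl group that bends the C2 alkyne towards its partner, the electron-poor ring that resists thermal decomposition and the strong C(sp)–Br bonds. High dilution in a large excess of donor is chosen so that each aryl radical is capped bimolecularly before it can attack another molecule of 9 or the sulfonyl arene.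

Step 6
Reactants: 12 5,6-dibromo-1-tosylindole
Product: 13 5,6-dibromo-1H-indole
Conditions: KOH, THF/MeOH/H2O, 60 °C
Reagents that add atoms: none
Why: Sulfonamide cleavage by nucleophilic attack at sulfur, with the indolide made a better leaving group by the two bromines; the aryl bromides are inert to hydroxide, which is why a reductive detosylation is avoided.

Step 7
Reactants: 13 5,6-dibromo-1H-indole
Product: 15 2,3,5,6-tetrabromo-1H-indole, via 3,5,6-tribromo-1H-indole 14 (not isolated)
Conditions: NBS (2.05 equiv), anhydrous THF, −78 → 0 °C, dark
Reagents that add atoms: N-bromosuccinimide, O=C1CCC(=O)N1Br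
Why: Electrophilic aromatic substitution of the free indole: C3 should react first and the second bromine should enter C2 (directly or via a 3,3-dibromo-3H-indole and 1,2-bromine shift), while the benzo ring deactivated by two bromines and the exclusion of water (no oxindole formation) should hold the reaction at the 2,3-dibromide.

Compound list
1 | 3-bromo-1-(triisopropylsilyl)pyrrole | CC(C)[Si](C(C)C)(C(C)C)n1ccc(Br)c1 | starting material
2 | 3-bromo-1H-pyrrole | Brc1cc[nH]c1 | intermediate
3 | 3-bromo-1-tosylpyrrole | Cc1ccc(cc1)S(=O)(=O)n1ccc(Br)c1 | intermediate
4 | 3-bromo-2-lithio-1-tosylpyrrole | [Li]c1c(Br)ccn1S(=O)(=O)c1ccc(C)cc1 | intermediate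
5 | 3-bromo-2-iodo-1-tosylpyrrole | Cc1ccc(cc1)S(=O)(=O)n1ccc(Br)c1I | intermediate
6 | trimethylsilylacetylene | C[Si](C)(C)C#C | starting material
7 | 3-bromo-1-tosyl-2-[(trimethylsilyl)ethynyl]pyrrole | Cc1ccc(cc1)S(=O)(=O)n1ccc(Br)c1C#C[Si](C)(C)C | intermediate
8 | 1-tosyl-2,3-bis[(trimethylsilyl)ethynyl]pyrrole | Cc1ccc(cc1)S(=O)(=O)n1ccc(C#C[Si](C)(C)C)c1C#C[Si](C)(C)C | intermediate
9 | 2,3-bis(bromoethynyl)-1-tosylpyrrole | BrC#Cc1ccn(S(=O)(=O)c2ccc(C)cc2)c1C#CBr | intermediate
10 | 1,4-cyclohexadiene | C1C=CCC=C1 | starting material
11 | 5,6-dibromo-1-tosylindole-4,7-diyl (σ,σ-diradical) | Cc1ccc(cc1)S(=O)(=O)n1ccc2[c]c(Br)c(Br)[c]c21 | intermediate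
12 | 5,6-dibromo-1-tosylindole | Cc1ccc(cc1)S(=O)(=O)n1ccc2cc(Br)c(Br)cc21 | intermediate
13 | 5,6-dibromo-1H-indole | Brc1cc2cc[nH]c2cc1Br | intermediate
14 | 3,5,6-tribromo-1H-indole | Brc1c[nH]c2cc(Br)c(Br)cc12 | intermediate
15 | 2,3,5,6-tetrabromo-1H-indole | Brc1cc2[nH]c(Br)c(Br)c2cc1Br | target

Total step count: 7. Longest linear sequence: 7 steps (1 → 15).

Steps most likely to fail

Step 5 (the step carrying the new-method label). The cyclisation may be too slow at a temperature the bromoalkynes tolerate. Bromine would then be lost from the alkyne termini by homolysis or by addition–elimination of donor-derived radicals, or the enediyne would oligomerise, giving debrominated indoles or none. The fallback gives up building the benzo ring and reaches the same intermediate by known electrophilic chemistry on a preformed indole. No pyrrole intermediate of the route can serve once ring construction is abandoned, so it sets out from no numbered compound but from commercial methyl 1H-indole-3-carboxylate F1. The C3 ester deactivates the pyrrole ring, so bromine in acetic acid at room temperature should enter C5 and C6 and give methyl 5,6-dibromo-1H-indole-3-carboxylate F2. Saponification (NaOH, MeOH/H2O, reflux, then acid) should give 5,6-dibromo-1H-indole-3-carboxylic acid F3. Thermal protodecarboxylation (hot aqueous acid or quinoline) should then give 5,6-dibromo-1H-indole, where the fallback comes back to the route at 13, directly before step 7.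

Step 3. Oxidative addition into the C3–Br bond may stall after the first coupling, while copper-mediated dimerisation consumes the alkyne and prolonged heating in amine erodes the N-tosyl group. The fallback sets out from 5 and separates the two couplings. Only the iodide is coupled (PdCl2(PPh3)2, CuI, Et3N, rt, 1.1 equiv of 6) and the monoalkyne 7 is isolated. The second alkyne is then introduced without copper or base by Stille coupling of 7 with commercial tributyl[(trimethylsilyl)ethynyl]stannane (Pd(PPh3)4, toluene, 100 °C). The fallback comes back to the route at 8.

Step 7. The free 3-bromoindole stage may be over-oxidised by traces of water (oxindole formation), brominated on nitrogen, or the acid- and light-sensitive NH-2,3-dibromoindole may decompose during reaction and isolation. The fallback sets out from 12 and installs both pyrrole-ring bromines while nitrogen is still sulfonylated. Bromine in CH2Cl2 at 0 °C should brominate C3 to give 3,5,6-tribromo-1-tosylindole F4. LDA at −78 °C should then remove the C2 proton, flanked by N-sulfonyl and C3–Br, without touching the aryl bromides, to give 3,5,6-tribromo-2-lithio-1-tosylindole F5. Quenching with 1,2-dibromotetrachloroethane should give 2,3,5,6-tetrabromo-1-tosylindole F6. Mild hydroxide cleavage of the now very labile sulfonamide (KOH, THF/MeOH/H2O, rt) comes back to the route at the target 15, with step 6 no longer needed.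

Further compounds
F1 | step 5 | methyl 1H-indole-3-carboxylate | COC(=O)c1c[nH]c2ccccc12
F2 | step 5 | methyl 5,6-dibromo-1H-indole-3-carboxylate | COC(=O)c1c[nH]c2cc(Br)c(Br)cc12
F3 | step 5 | 5,6-dibromo-1H-indole-3-carboxylic acid | OC(=O)c1c[nH]c2cc(Br)c(Br)cc12
F0 | step 3 | none | none
F4 | step 7 | 3,5,6-tribromo-1-tosylindole | Cc1ccc(cc1)S(=O)(=O)n1cc(Br)c2cc(Br)c(Br)cc21
F5 | step 7 | 3,5,6-tribromo-2-lithio-1-tosylindole | Cc1ccc(cc1)S(=O)(=O)n1c([Li])c(Br)c2cc(Br)c(Br)cc21
F6 | step 7 | 2,3,5,6-tetrabromo-1-tosylindole | Cc1ccc(cc1)S(=O)(=O)n1c(Br)c(Br)c2cc(Br)c(Br)cc21
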